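**Plan**
- Retrosynthetic cuts: the O15–acyl bond; in ring A the C4–C18 and C3–C4 bonds (two ester-enolate alkylations); the C8=C17 methylene is traced back to a ring B C7=C8 alkene carrying O17; ring B is then cut at C5–C6 and C9–C10.
- Enabling feature: ring B holds the quaternary C10 between C5 and C9. With its alkene moved to C7=C8 it is the cyclohexene formed from an α-methyl enal (C1, C10, C20, C5 with the C4/C19 arm) and a C6–C9 diene that already bears C17 and the C11–C16 chain.
- Forward order: diene 10 from geranyl acetate (steps 1–7); enal 13 by cross-metathesis (step 8); ring B by catalysed cycloaddition (step 9); C1 extended to C3, alkene transposed to C8=C17, ring A closed and methylated (steps 10–20); deprotection and O15 oleoylation (steps 21–22).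
- Stereochemistry: C5, C9 and C10 from the oxazaborolidinium-controlled exo cycloaddition (E enal, E diene terminus); C4 from α-face methylation of the ring A enolate, anti to the axial C20 methyl; C13=C14 (E) from geranyl acetate; the Z alkene of the acyl chain from oleic acid.

Key step: step 9

Remark: labdane numbering (C1–C20) is used for every intermediate; 4,4-diethoxybut-1-ene and methacrolein are taken as commercial and replace the dimethyl acetal route, so the acetal is diethyl.
Assumption: the catalyst binds enal 13 as it binds 2-methylacrolein (formyl C–H···O contact, s-trans enal), so the catalyst from (S)-diphenylprolinol should expose the Re face of C10; if the sense proves opposite, the catalyst from (R)-diphenylprolinol is used with nothing else changed.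

**Route**

Step 1
Reactants: 1 geranyl acetate
Product: 3 (2E)-3-methyl-6-oxohex-2-en-1-yl acetate, via 6,7-epoxygeranyl acetate 2 (not isolated)
Conditions: mCPBA, CH2Cl2, 0 °C; then H5IO6, THF/H2O, 0 °C to rt
Reagents that add atoms: mCPBA, OOC(=O)c1cccc(Cl)c1
Why: Prilezhaev epoxidation selects the electron-rich terminal trisubstituted alkene (the other alkene is deactivated by the allylic acetate), and periodic acid then cleaves the epoxide (Malaprade-type cleavage) to the aldehyde and acetone; no stereocentre is carried on.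

Step 2
Reactants: 3 (2E)-3-methyl-6-oxohex-2-en-1-yl acetate
Product: 5 (2E)-3-methylhept-2-en-6-yn-1-ol, via acetoxy alkyne 4 (not isolated)
Conditions: dimethyl (1-diazo-2-oxopropyl)phosphonate, K2CO3, MeOH, 0 °C to rt
Reagents that add atoms: dimethyl (1-diazo-2-oxopropyl)phosphonate (Ohira–Bestmann reagent), CC(=O)C(=[N+]=[N-])P(=O)(OC)OC
Why: Seyferth–Gilbert homologation in its Ohira–Bestmann form turns the formyl carbon (future C9) into the internal carbon of a terminal alkyne and adds C8, while K2CO3 in methanol also removes the acetate by transesterification.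

Step 3
Reactants: 5 (2E)-3-methylhept-2-en-6-yn-1-ol
Product: 6 tert-butyl{[(2E)-3-methylhept-2-en-6-yn-1-yl]oxy}diphenylsilane
Conditions: TBDPSCl, imidazole, DMF, rt
Reagents that add atoms: tert-butyl(chloro)diphenylsilane (TBDPSCl), CC(C)(C)[Si](Cl)(c1ccccc1)c1ccccc1
Why: standard silylation of the primary allylic alcohol (O15) gives an ether that should survive organolithium, hydride, mild-acid and enolate conditions until step 21.

Step 4
Reactants: 6 tert-butyl{[(2E)-3-methylhept-2-en-6-yn-1-yl]oxy}diphenylsilane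
Product: 7 (6E)-8-[(tert-butyldiphenylsilyl)oxy]-6-methyloct-6-en-2-yn-1-ol
Conditions: n-BuLi, THF, −78 °C; paraformaldehyde, −78 °C to rt; aq. NH4Cl
Reagents that add atoms: formaldehyde (from paraformaldehyde), C=O
Why: deprotonation of the terminal alkyne and 1,2-addition of the lithium acetylide to formaldehyde (alkynylation) installs C17 as a propargylic alcohol.

Step 5
Reactants: 7 (6E)-8-[(tert-butyldiphenylsilyl)oxy]-6-methyloct-6-en-2-yn-1-ol
Product: 8 (2E,6E)-8-[(tert-butyldiphenylsilyl)oxy]-6-methyl-2-(tributylstannyl)octa-2,6-dien-1-ol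
Conditions: Bu3SnH, PdCl2(PPh3)2 (2 mol%), THF, 0 °C to rt
Reagents that add atoms: tributyltin hydride, CCCC[SnH](CCCC)CCCC
Why: palladium-catalysed hydrostannation adds H and Sn syn across the alkyne with tin expected at C8, next to the hydroxymethyl group as is usual for 2-alkyn-1-ols, so that C17 and C11 end up cis on the C8=C9 alkene.

Step 6
Reactants: 8 (2E,6E)-8-[(tert-butyldiphenylsilyl)oxy]-6-methyl-2-(tributylstannyl)octa-2,6-dien-1-ol
Product: 9 (2Z,6E)-8-[(tert-butyldiphenylsilyl)oxy]-2-ethenyl-6-methylocta-2,6-dien-1-ol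
Conditions: vinyl bromide (1 M in THF), Pd(PPh3)4 (5 mol%), copper iodide CuI (10 mol%), CsF, DMF, 45 °C
Reagents that add atoms: vinyl bromide, C=CBr
Why: Stille coupling proceeds with retention at the alkenyl carbon, so the vinyl group (C7=C6) replaces tin trans to C11; CuI and fluoride assist transmetalation of the hindered stannane.

Step 7
Reactants: 9 (2Z,6E)-8-[(tert-butyldiphenylsilyl)oxy]-2-ethenyl-6-methylocta-2,6-dien-1-ol
Product: 10 diene, the O17 tert-butyldimethylsilyl ether of 9
Conditions: TBSCl, imidazole, DMF, 0 °C to rt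
Reagents that add atoms: tert-butyl(chloro)dimethylsilane (TBSCl), CC(C)(C)[Si](C)(C)Cl
Why: silylation masks the allylic alcohol for the Lewis-acid step with a group that can later be removed in the presence of the TBDPS ether.

Step 8
Reactants: 11 4,4-diethoxybut-1-ene; 12 methacrolein (3 equiv)
Product: 13 (2E)-5,5-diethoxy-2-methylpent-2-enal
Conditions: second-generation Grubbs catalyst RuCl2(=CHPh)(PCy3)(H2IMes) (3 mol%), CH2Cl2, 40 °C
Reagents that add atoms: none
Why: olefin cross-metathesis of a terminal alkene with methacrolein should give the trisubstituted enal as the E isomer (formyl trans to the chain), the preferred outcome for 2-methyl enals.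

Step 9
Reactants: 10 diene (1.2 equiv); 13 (2E)-5,5-diethoxy-2-methylpent-2-enal
Product: 14 ring B adduct, (5S,9S,10S)
Conditions: (S)-3,3-diphenyl-1-(2-methylphenyl)tetrahydro-1H,3H-pyrrolo[1,2-c][1,3,2]oxazaborole (20 mol%), Tf2NH (18 mol%), CH2Cl2, −78 to −20 °C
Reagents that add atoms: none
Why: The N-protonated oxazaborolidine, a cationic boron Lewis acid, binds the formyl oxygen of 13 and diene 10 adds in a concerted, asynchronous [4+2] cycloaddition that joins C6 to the β carbon C5 and C9 to the α carbon C10, the reaction type being the known oxazaborolidinium-catalysed Diels–Alder addition of 2-methylacrolein and related α-substituted enals to acyclic dienes. Ring B closes as a C7=C8 cyclohexene by intermolecular, suprafacial union of the four diene carbons C6–C9 with C5 and C10, both ring bonds forming in the one step. C10 is set by the catalyst, whose aryl group covers the Si face of the bound s-trans enal so that C9 should add to the Re face of C10 (10S in 14). C5 follows from C10 through the E geometry of the enal, which keeps the C4 arm trans to the formyl group (5S). C9 follows from the E-configured C8=C9 diene terminus together with the formyl-exo, methyl-endo transition state that α-methyl enals prefer, which places C11 cis to C20 (9S). The step needs ortho regiochemistry, secured by the C9 alkyl terminus whose directing effect outweighs that of the C8 silyloxymethyl group and is reinforced by Lewis-acid activation, exo selectivity, secured by the α-methyl group, and face selectivity, secured by the catalyst.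

Step 10
Reactants: 14 ring B adduct
Product: 15 methyl (E)-acrylate (C1=C2–C3O2Me on C10)
Conditions: trimethyl phosphonoacetate, NaH, THF, 0 to 50 °C
Reagents that add atoms: trimethyl phosphonoacetate, COC(=O)CP(=O)(OC)OC
Why: Horner–Wadsworth–Emmons olefination of the non-enolisable neopentyl aldehyde adds C2 and C3 as an (E)-acrylate without touching a stereocentre.

Step 11
Reactants: 15 methyl (E)-acrylate
Product: 16 saturated methyl ester (C1H2–C2H2–C3O2Me)
Conditions: Mg, MeOH, 0 °C to rt
Reagents that add atoms: none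
Why: dissolving-metal conjugate reduction (electron transfer from Mg to the enoate, protonation by methanol) saturates only the C1=C2 bond and leaves the isolated trisubstituted alkenes, the acetal and both silyl ethers alone.

Step 12
Reactants: 16 saturated methyl ester
Product: 17 allylic alcohol (free O17–H)
Conditions: PPTS, EtOH, 40 °C
Reagents that add atoms: none
Why: mild acid-catalysed ethanolysis cleaves the primary TBS ether much faster than the TBDPS ether, and ethanol as solvent makes any exchange at the diethyl acetal degenerate.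

Step 13
Reactants: 17 allylic alcohol
Product: 20 exocyclic methylene ester (C8=C17), via allylic sulfonylhydrazine 18 (not isolated), via allylic diazene 19 (not isolated)
Conditions: 2-nitrobenzenesulfonylhydrazide, PPh3, DEAD, THF, −30 °C; then rt
Reagents that add atoms: none
Why: Mitsunobu displacement of the primary allylic alcohol by the sulfonylhydrazide, loss of sulfinic acid and retro-ene loss of N2 from the allylic diazene (reductive 1,3-transposition) deliver hydrogen to C7 and move the alkene to C8=C17; C7 becomes CH2, so no stereocentre arises.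

Step 14
Reactants: 20 exocyclic methylene ester
Product: 21 primary alcohol (C3–OH)
Conditions: iBu2AlH, CH2Cl2, −78 to 0 °C; aq. Rochelle salt
Reagents that add atoms: none
Why: hydride reduction of the methyl ester to the primary alcohol; acetal, silyl ether and alkenes are inert to iBu2AlH.

Step 15
Reactants: 21 primary alcohol
Product: 22 primary bromide (C3–Br)
Conditions: CBr4, PPh3, imidazole, CH2Cl2, 0 °C
Reagents that add atoms: carbon tetrabromide, BrC(Br)(Br)Br
Why: Appel bromination (SN2 on the alkoxyphosphonium ion) under imidazole buffering converts C3–OH into the bromide without acid that could touch the acetal.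

Step 16
Reactants: 22 primary bromide
Product: 23 C19 aldehyde
Conditions: PPTS, acetone/H2O (9:1), 50 °C
Reagents that add atoms: water, O
Why: acid-catalysed acetal hydrolysis unmasks the C19 aldehyde, PPTS being too weak to isomerise the C8=C17 alkene or cleave the TBDPS ether.

Step 17
Reactants: 23 C19 aldehyde
Product: 24 C19 carboxylic acid
Conditions: NaClO2, NaH2PO4, 2-methyl-2-butene, t-BuOH/H2O, rt
Reagents that add atoms: sodium chlorite, [Na+].[O-]Cl=O
Why: Pinnick oxidation converts the aldehyde into the acid, with 2-methyl-2-butene scavenging HOCl so that the alkenes are spared.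

Step 18
Reactants: 24 C19 carboxylic acid
Product: 25 2-(trimethylsilyl)ethyl ester
Conditions: 2-(trimethylsilyl)ethanol, DCC, DMAP (cat.), CH2Cl2, 0 °C to rt
Reagents that add atoms: 2-(trimethylsilyl)ethanol, C[Si](C)(C)CCO
Why: Steglich esterification gives an ester whose later cleavage takes place at silicon and not at the hindered C19 carbonyl.

Step 19
Reactants: 25 2-(trimethylsilyl)ethyl ester
Product: 26 bicyclic ester (ring A closed, C4 epimers)
Conditions: LiN(iPr)2, THF/DMPU, −78 °C to rt, high dilution
Reagents that add atoms: none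
Why: intramolecular ester-enolate alkylation (6-exo-tet SN2 of the C4 enolate on C3–Br) closes ring A as a trans-decalin, the ring fusion being fixed by C5 and C10; the C4 configuration formed here is erased in step 20.

Step 20
Reactants: 26 bicyclic ester
Product: 27 2-(trimethylsilyl)ethyl 15-[(tert-butyldiphenylsilyl)oxy]labda-8(17),13E-dien-19-oate
Conditions: LiN(iPr)2, THF, −78 to 0 °C; MeI, DMPU, −78 °C to rt
Reagents that add atoms: iodomethane, CI
Why: ester-enolate alkylation in which MeI should attack the C4 enolate from the equatorial α face, away from the axial C20 methyl that blocks the β face by 1,3-diaxial repulsion, making C18 equatorial and the ester axial (C19), i.e. 4S.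

Step 21
Reactants: 27 2-(trimethylsilyl)ethyl 15-[(tert-butyldiphenylsilyl)oxy]labda-8(17),13E-dien-19-oate
Product: 28 isocupressic acid [(4S,5R,9S,10R)-15-hydroxylabda-8(17),13E-dien-19-oic acid]
Conditions: Bu4NF, THF, rt to 40 °C; aq. NH4Cl
Reagents that add atoms: none
Why: fluoride cleaves the Si–O bond of the TBDPS ether and triggers β-elimination of the 2-(trimethylsilyl)ethyl ester (attack at silicon, loss of ethene), so the hindered C19 acid is freed without hydrolysis at the carbonyl.

Step 22
Reactants: 28 isocupressic acid; 29 oleic acid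
Product: 31 15-O-oleoylisocupressic acid (CNP0287077.1), via oleoyl chloride 30 (not isolated)
Conditions: 29, (COCl)2, DMF (cat.), CH2Cl2, rt, evaporate; then 28, pyridine, DMAP (cat.), CH2Cl2, 0 °C; aq. NaHCO3 work-up
Reagents that add atoms: none
Why: nucleophile-catalysed acylation of the primary allylic alcohol O15 by the acid chloride; the axial, neopentyl-like C19 carboxyl is not acylated productively and is returned as the free acid on bicarbonate work-up, and the Z alkene of the acyl chain is untouched.

**Compound list**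

1 | geranyl acetate, (2E)-3,7-dimethylocta-2,6-dien-1-yl acetate | CC(C)=CCC/C(C)=C/COC(C)=O | starting material
2 | 6,7-epoxygeranyl acetate (racemic, not isolated) | CC(=O)OC/C=C(C)/CCC1OC1(C)C | intermediate
3 | (2E)-3-methyl-6-oxohex-2-en-1-yl acetate | CC(=O)OC/C=C(C)/CCC=O | intermediate
4 | (2E)-3-methylhept-2-en-6-yn-1-yl acetate (not isolated) | CC(=O)OC/C=C(C)/CCC#C | intermediate
5 | (2E)-3-methylhept-2-en-6-yn-1-ol | OC/C=C(C)/CCC#C | intermediate
6 | tert-butyl{[(2E)-3-methylhept-2-en-6-yn-1-yl]oxy}diphenylsilane | C#CCC/C(C)=C/CO[Si](c1ccccc1)(c1ccccc1)C(C)(C)C | intermediate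
7 | (6E)-8-[(tert-butyldiphenylsilyl)oxy]-6-methyloct-6-en-2-yn-1-ol | OCC#CCC/C(C)=C/CO[Si](c1ccccc1)(c1ccccc1)C(C)(C)C | intermediate
8 | (2E,6E)-8-[(tert-butyldiphenylsilyl)oxy]-6-methyl-2-(tributylstannyl)octa-2,6-dien-1-ol (Sn on C8, trans to C11) | CCCC[Sn](CCCC)(CCCC)/C(CO)=C/CC/C(C)=C/CO[Si](c1ccccc1)(c1ccccc1)C(C)(C)C | intermediate
9 | (2Z,6E)-8-[(tert-butyldiphenylsilyl)oxy]-2-ethenyl-6-methylocta-2,6-dien-1-ol (vinyl trans to C11) | C=C/C(CO)=C/CC/C(C)=C/CO[Si](c1ccccc1)(c1ccccc1)C(C)(C)C | intermediate
10 | diene: O17 tert-butyldimethylsilyl ether of 9, (2Z,6E)-configured nona-2,6,8-triene with C6=C7–C8(C17H2OTBS)=C9 and O15 TBDPS | C=C/C(CO[Si](C)(C)C(C)(C)C)=C/CC/C(C)=C/CO[Si](c1ccccc1)(c1ccccc1)C(C)(C)C | intermediate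
11 | 4,4-diethoxybut-1-ene | C=CCC(OCC)OCC | starting material
12 | methacrolein, 2-methylprop-2-enal | C=C(C)C=O | starting material
13 | (2E)-5,5-diethoxy-2-methylpent-2-enal | O=C/C(C)=C/CC(OCC)OCC | intermediate
14 | ring B adduct, (1S,2S,6S)-3-{[tert-butyl(dimethyl)silyl]oxymethyl}-2-{(3E)-5-[tert-butyl(diphenyl)silyl]oxy-3-methylpent-3-enyl}-6-(2,2-diethoxyethyl)-1-methylcyclohex-3-ene-1-carbaldehyde; labdane locants 5S,9S,10S: 10β-CH3, 10α-CHO, 5α-H, 9α-H, C7=C8 | CC(C)(C)[Si](C)(C)OCC1=CC[C@@H](CC(OCC)OCC)[C@](C)(C=O)[C@H]1CC/C(C)=C/CO[Si](c2ccccc2)(c2ccccc2)C(C)(C)C | intermediate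
15 | 14 with the formyl group replaced by (E)-CH=CH–CO2CH3 (C1=C2, C3 ester); configuration at C5, C9, C10 as in 14 | CC(C)(C)[Si](C)(C)OCC1=CC[C@@H](CC(OCC)OCC)[C@](C)(/C=C/C(=O)OC)[C@H]1CC/C(C)=C/CO[Si](c2ccccc2)(c2ccccc2)C(C)(C)C | intermediate
16 | 15 with C1–C2 saturated (C10–CH2CH2CO2CH3) | CC(C)(C)[Si](C)(C)OCC1=CC[C@@H](CC(OCC)OCC)[C@](C)(CCC(=O)OC)[C@H]1CC/C(C)=C/CO[Si](c2ccccc2)(c2ccccc2)C(C)(C)C | intermediate
17 | 16 with free C17 hydroxyl (C8–CH2OH) | OCC1=CC[C@@H](CC(OCC)OCC)[C@](C)(CCC(=O)OC)[C@H]1CC/C(C)=C/CO[Si](c2ccccc2)(c2ccccc2)C(C)(C)C | intermediate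
18 | N-(C17-allyl)-N-(2-nitrobenzenesulfonyl)hydrazine derived from 17 (not isolated) | NN(CC1=CC[C@@H](CC(OCC)OCC)[C@](C)(CCC(=O)OC)[C@H]1CC/C(C)=C/CO[Si](c2ccccc2)(c2ccccc2)C(C)(C)C)S(=O)(=O)c1ccccc1[N+](=O)[O-] | intermediate
19 | C17 allylic monoalkyl diazene (C17–N=NH, not isolated) | N=NCC1=CC[C@@H](CC(OCC)OCC)[C@](C)(CCC(=O)OC)[C@H]1CC/C(C)=C/CO[Si](c2ccccc2)(c2ccccc2)C(C)(C)C | intermediate
20 | methyl ester with ring B as a cyclohexane bearing the C8=C17 exocyclic methylene; 5α-H, 9α-H, 10β-CH3; C5 arm CH2CH(OEt)2, C10 arm CH2CH2CO2CH3 | C=C1CC[C@@H](CC(OCC)OCC)[C@](C)(CCC(=O)OC)[C@H]1CC/C(C)=C/CO[Si](c2ccccc2)(c2ccccc2)C(C)(C)C | intermediate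
21 | 20 with C10 arm CH2CH2CH2OH (C3–OH) | C=C1CC[C@@H](CC(OCC)OCC)[C@](C)(CCCO)[C@H]1CC/C(C)=C/CO[Si](c2ccccc2)(c2ccccc2)C(C)(C)C | intermediate
22 | 21 with C3–Br | C=C1CC[C@@H](CC(OCC)OCC)[C@](C)(CCCBr)[C@H]1CC/C(C)=C/CO[Si](c2ccccc2)(c2ccccc2)C(C)(C)C | intermediate
23 | 22 with C5 arm CH2CHO (C19 aldehyde) | C=C1CC[C@@H](CC=O)[C@](C)(CCCBr)[C@H]1CC/C(C)=C/CO[Si](c2ccccc2)(c2ccccc2)C(C)(C)C | intermediate
24 | 22 with C5 arm CH2CO2H (C19 acid) | C=C1CC[C@@H](CC(=O)O)[C@](C)(CCCBr)[C@H]1CC/C(C)=C/CO[Si](c2ccccc2)(c2ccccc2)C(C)(C)C | intermediate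
25 | 2-(trimethylsilyl)ethyl ester of 24 | C=C1CC[C@@H](CC(=O)OCC[Si](C)(C)C)[C@](C)(CCCBr)[C@H]1CC/C(C)=C/CO[Si](c2ccccc2)(c2ccccc2)C(C)(C)C | intermediate
26 | 2-(trimethylsilyl)ethyl 15-[(tert-butyldiphenylsilyl)oxy]-18-norlabda-8(17),13E-dien-19-oate, trans-decalin, mixture of C4 epimers | C=C1CC[C@@H]2[C@](C)(CCCC2C(=O)OCC[Si](C)(C)C)[C@H]1CC/C(C)=C/CO[Si](c3ccccc3)(c3ccccc3)C(C)(C)C | intermediate
27 | 2-(trimethylsilyl)ethyl (4S,5R,9S,10R)-15-[(tert-butyldiphenylsilyl)oxy]labda-8(17),13E-dien-19-oate | C=C1CC[C@@H]2[C@](C)(CCC[C@]2(C)C(=O)OCC[Si](C)(C)C)[C@H]1CC/C(C)=C/CO[Si](c3ccccc3)(c3ccccc3)C(C)(C)C | intermediate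
28 | isocupressic acid, (4S,5R,9S,10R)-15-hydroxylabda-8(17),13E-dien-19-oic acid | C=C1CC[C@@H]2[C@](C)(CCC[C@]2(C)C(=O)O)[C@H]1CC/C(C)=C/CO | intermediate
29 | oleic acid, (9Z)-octadec-9-enoic acid | CCCCCCCC/C=C\CCCCCCCC(=O)O | starting material
30 | oleoyl chloride (not isolated) | CCCCCCCC/C=C\CCCCCCCC(=O)Cl | intermediate
31 | (4S,5R,9S,10R)-15-[(9Z)-octadec-9-enoyloxy]labda-8(17),13E-dien-19-oic acid (CNP0287077.1) | C=C1CC[C@@H]2[C@](C)(CCC[C@]2(C)C(=O)O)[C@H]1CC/C(C)=C/COC(=O)CCCCCCC/C=C\CCCCCCCC | target

**Totals and risks**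

Total step count: 22. Longest linear sequence: 21 steps (steps 1–7 and 9–22, from geranyl acetate 1).

Steps most likely to fail:

1. Step 9. The cycloaddition joins a trisubstituted enal to a 1,2-disubstituted diene and may be slow. Warming would then erode exo and facial selectivity, and the cationic boron acid may ionise the acetal or the allylic silyl ether. The fallback sets out from 10 and 13 and returns at 14, with the chirality taken from a resolution instead of the catalyst. The two fragments are combined with MeAlCl2 in CH2Cl2 at −78 °C, which should give the racemic adduct F1 with the same ortho, exo relative configuration. Condensation with (1R,2R)-N,N'-dimethyl-1,2-diphenylethane-1,2-diamine over molecular sieves should give two diastereomeric imidazolidines, the aminal of 14 F2 and the aminal of ent-14 F3, to be separated on silica. Brief two-phase treatment of F2 with dilute aqueous acid should release 14, the aminal hydrolysing far faster than the acetal or the silyl ethers.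

2. Step 5. Tin may be delivered in part to C9 instead of C8, giving an isomeric stannane that would lead to the wrong diene substitution pattern. The fallback sets out from 6 and returns at 9, with an ester directing the regiochemistry. Lithiation of 6 and trapping with methyl chloroformate should give the ynoate F4. Hydrostannation with Bu3SnH and Pd(PPh3)4 places tin reliably α to the ester with syn addition, giving the stannyl enoate F5. Stille coupling with vinyl bromide gives the dienoate F6, which is reduced at once with iBu2AlH to dienol 9.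

3. Step 22. Acylation may be diverted to the free C19 carboxyl (mixed anhydride formation consuming the acid chloride), leaving O15 incompletely acylated. The fallback sets out from 27 and returns at 31, with the carboxyl kept masked during acylation. Buffered HF·pyridine in THF should remove only the TBDPS ether to give the hydroxy ester F7. Steglich esterification with oleic acid 29 (DCC, DMAP) gives the oleate ester F8. Fluoride (Bu4NF, THF) then cleaves the 2-(trimethylsilyl)ethyl ester at silicon to give 31.

**Further compounds**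

F1 | step 9 | racemic adduct (1:1 mixture of 14 and its enantiomer) | CC(C)(C)[Si](C)(C)OCC1=CC[C@@H](CC(OCC)OCC)[C@](C)(C=O)[C@H]1CC/C(C)=C/CO[Si](c2ccccc2)(c2ccccc2)C(C)(C)C.CC(C)(C)[Si](C)(C)OCC1=CC[C@H](CC(OCC)OCC)[C@@](C)(C=O)[C@@H]1CC/C(C)=C/CO[Si](c2ccccc2)(c2ccccc2)C(C)(C)C
F2 | step 9 | aminal of 14: (4R,5R)-1,3-dimethyl-4,5-diphenylimidazolidin-2-yl group in place of the formyl group | CC(C)(C)[Si](C)(C)OCC1=CC[C@@H](CC(OCC)OCC)[C@](C)(C2N(C)[C@H](c3ccccc3)[C@@H](c3ccccc3)N2C)[C@H]1CC/C(C)=C/CO[Si](c4ccccc4)(c4ccccc4)C(C)(C)C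
F3 | step 9 | aminal of ent-14 with the same (4R,5R)-imidazolidine (discarded diastereomer) | CC(C)(C)[Si](C)(C)OCC1=CC[C@H](CC(OCC)OCC)[C@@](C)(C2N(C)[C@H](c3ccccc3)[C@@H](c3ccccc3)N2C)[C@@H]1CC/C(C)=C/CO[Si](c4ccccc4)(c4ccccc4)C(C)(C)C
F4 | step 5 | methyl (6E)-8-[(tert-butyldiphenylsilyl)oxy]-6-methyloct-6-en-2-ynoate | COC(=O)C#CCC/C(C)=C/CO[Si](c1ccccc1)(c1ccccc1)C(C)(C)C
F5 | step 5 | methyl (2E,6E)-8-[(tert-butyldiphenylsilyl)oxy]-6-methyl-2-(tributylstannyl)octa-2,6-dienoate | CCCC[Sn](CCCC)(CCCC)/C(C(=O)OC)=C/CC/C(C)=C/CO[Si](c1ccccc1)(c1ccccc1)C(C)(C)C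
F6 | step 5 | methyl (2Z,6E)-8-[(tert-butyldiphenylsilyl)oxy]-2-ethenyl-6-methylocta-2,6-dienoate | C=C/C(C(=O)OC)=C/CC/C(C)=C/CO[Si](c1ccccc1)(c1ccccc1)C(C)(C)C
F7 | step 22 | 2-(trimethylsilyl)ethyl isocupressate (free O15–H) | C=C1CC[C@@H]2[C@](C)(CCC[C@]2(C)C(=O)OCC[Si](C)(C)C)[C@H]1CC/C(C)=C/CO
F8 | step 22 | 2-(trimethylsilyl)ethyl 15-O-oleoylisocupressate | C=C1CC[C@@H]2[C@](C)(CCC[C@]2(C)C(=O)OCC[Si](C)(C)C)[C@H]1CC/C(C)=C/COC(=O)CCCCCCC/C=C\CCCCCCCC
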